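**Retrosynthetic overview**

1. Lignan numbering is used. C7 and C7' are the ArCH–O carbons: C7 carries the free-phenol aryl Ar1 (endo) and C7' the prenyloxy aryl Ar2 (exo). C8/C8' are the ring-fusion carbons and C9/C9' the OCH2 carbons. Ring A is C7–O–C9'–C8'–C8 and ring B is C7'–O–C9–C8–C8'.
2. Feature used: in ring B the donor-substituted C7' and C8 are linked only through C8' and through the O–C9H2 bridge. With C7 written as a lactone carbonyl, C8 becomes an acceptor carbon. C7' and C8 are then the two ends of a donor–acceptor cyclopropane (C7'–C8'–C8) fused to ring A, and the O–C9 bridge is formaldehyde.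
3. Late disconnections: the prenyl ether comes from an allyl ether and the phenol from a TIPS ether. C7–Ar1 and C7–H come from aryllithium addition to the ring A lactone and convex-face silane reduction (Ar1 endo). C8–H comes from C8–CO2Me, a removable second acceptor, added because a lactone alone polarises an arylcyclopropane too weakly.
4. Key disconnection: C8–C9 and O–C7' of ring B come from the ester-activated 6-aryl-3-oxabicyclo[3.1.0]hexan-2-one plus CH2O. The cyclopropane comes from O-allylconiferaldehyde and dimethyl bromomalonate by organocatalytic Michael-initiated ring closure, then reduction and lactonisation.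
5. Ring order: cyclopropane, ring A (as lactone), ring B (cyclopropane consumed), then the ring A carbonyl is turned into the C7 centre. Only C8' is carried over from the catalytic step, and it relays to C8, C7' and C7.

Key step: step 4

Assumption: the sense of induction in step 2 follows the usual shielding model for diarylprolinol silyl ether iminium ions, by which the (R)-catalyst should give the (2S,3R)-cyclopropane. If the assignment of 5 or 7 showed the opposite, the equally available (S)-catalyst would be used.

**Route**

Step 1
Reactants: 1 coniferaldehyde; 2 allyl bromide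
Product: 3 (E)-3-[4-(allyloxy)-3-methoxyphenyl]prop-2-enal
Conditions: allyl bromide (1.2 equiv), K2CO3 (1.5 equiv), acetone, 50 °C
Reagents that add atoms: allyl bromide (2), C=CCBr
Why: Williamson etherification of the phenoxide is reliable, and the allyl ether stands in for the prenyl ether because its monosubstituted alkene should tolerate the Lewis acids and formaldehyde met later while keeping the ring a strong donor.

Step 2
Reactants: 3 (E)-3-[4-(allyloxy)-3-methoxyphenyl]prop-2-enal; 4 dimethyl bromomalonate
Product: 5 dimethyl (2S,3R)-2-formyl-3-[4-(allyloxy)-3-methoxyphenyl]cyclopropane-1,1-dicarboxylate (formyl and aryl trans)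
Conditions: (R)-α,α-diphenylprolinol trimethylsilyl ether (20 mol %), 2,6-lutidine (1.1 equiv), CH2Cl2, 0 °C → rt
Reagents that add atoms: dimethyl bromomalonate (4), COC(=O)C(Br)C(=O)OC
Why: In this iminium–enamine Michael-initiated ring closure the bromomalonate adds to the β-carbon (C7') on the face left open by the CPh2OSiMe3 group and the enamine then displaces bromide (3-exo-tet), which sets C7' under catalyst control and C8' trans to it, the weak base 2,6-lutidine being chosen so that the product is not ring-opened.

Step 3
Reactants: 5 dimethyl (2S,3R)-2-formyl-3-[4-(allyloxy)-3-methoxyphenyl]cyclopropane-1,1-dicarboxylate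
Product: 7 methyl (1R,5S,6R)-6-[4-(allyloxy)-3-methoxyphenyl]-2-oxo-3-oxabicyclo[3.1.0]hexane-1-carboxylate (aryl exo), via hydroxymethyl diester 6 (not isolated)
Conditions: NaBH4, MeOH, 0 °C; aq NH4Cl; crude 6, DBU (10 mol %), toluene, rt
Reagents that add atoms: none
Why: Chemoselective borohydride reduction of the aldehyde leaves the malonate esters untouched, and the new C9' hydroxyl lactonises on the one ester cis to it, which closes ring A, fixes C8 without choice and leaves the other ester as second acceptor.

Step 4
Reactants: 7 methyl (1R,5S,6R)-6-[4-(allyloxy)-3-methoxyphenyl]-2-oxo-3-oxabicyclo[3.1.0]hexane-1-carboxylate; 8 formaldehyde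
Product: 9 methyl (1S,5S,6R)-6-[4-(allyloxy)-3-methoxyphenyl]-2-oxo-3,7-dioxabicyclo[3.3.0]octane-1-carboxylate (cis-fused, aryl exo, ester on the convex face)
Conditions: CH2O gas (about 5 equiv, from paraformaldehyde cracked in a separate flask), Sc(OTf)3 (10 mol %), 4 Å MS, CH2Cl2 (dilute), −30 °C → rt
Reagents that add atoms: formaldehyde (8), C=O
Why: Proposed new method: Sc(OTf)3 chelated by the lactone and ester carbonyls of 7 polarises the exocyclic C7'–C8 bond, the one cyclopropane bond that overlaps with both acceptor π systems and ends at the carbon bearing the 4-allyloxy-3-methoxyphenyl donor, and opens it to a contact pair of a quinone-methide-like C7' cation and a scandium-bound C8 enolate while C8' stays sp3 and keeps the absolute configuration. Formaldehyde then bridges this 1,3-dipole with its oxygen on C7' and its carbon (C9) on C8; the closest known reaction type is the Lewis-acid (3+2) annulation of 2-arylcyclopropane-1,1-diesters with aryl or alkyl aldehydes to tetrahydrofurans, which has not been shown for formaldehyde or for a lactone-fused cyclopropane. Ring B closes either by 5-(enolexo)-endo-trig attack of C8 on the O-bound oxocarbenium carbon C9 (oxygen first, the order accepted for the diester annulation) or by 5-exo-trig attack of the C9 alkoxide on the C7' cation (carbon first, plausible for so electrophilic an aldehyde), and both orders give the same constitution. C8 is controlled by C8' through ring A, because C9 can only be tied to C7' on the face of the lactone that carries C7' (a trans-fused bicyclo[3.3.0]octane is out of reach), which leaves the ester on the convex face. C7' is not relayed from the cyclopropane, since a strictly SN2-like opening would invert it and turn the aryl group endo; with this strong donor the cation should instead live long enough to close through the rotamer that turns the aryl group away from C9', and reversible C7'–O ionisation under the Lewis acid should correct any endo isomer, so that C8' again decides in favour of the exo (convex-face) aryl group. The step needs capture by formaldehyde to outrun proton loss from C8', arene alkylation, ester participation and a second formaldehyde uptake, which the excess of monomeric aldehyde, low temperature, dilution, molecular sieves and the poorly nucleophilic allyl (rather than prenyl) ether are meant to secure.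

Step 5
Reactants: 9 methyl (1S,5S,6R)-6-[4-(allyloxy)-3-methoxyphenyl]-2-oxo-3,7-dioxabicyclo[3.3.0]octane-1-carboxylate
Product: 10 (1S,5S,6R)-6-[4-(allyloxy)-3-methoxyphenyl]-3,7-dioxabicyclo[3.3.0]octan-2-one (exo-aryl furofuranone)
Conditions: LiCl (3 equiv), H2O (2 equiv), DMSO, 130 °C
Reagents that add atoms: none
Why: In this Krapcho dealkoxycarbonylation chloride attacks the methyl group, the carboxylate loses CO2 and the lactone enolate can be protonated at C8 only to the cis-fused bicycle, while the C9–O bond lies near the nodal plane of the enolate (β-elimination disfavoured) and the temperature stays below that needed for an aromatic Claisen rearrangement.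

Step 6
Reactants: 11 4-bromo-2-methoxyphenol; 12 chlorotriisopropylsilane
Product: 13 (4-bromo-2-methoxyphenoxy)triisopropylsilane
Conditions: TIPSCl, imidazole, DMF, rt
Reagents that add atoms: chlorotriisopropylsilane (12), CC(C)[Si](Cl)(C(C)C)C(C)C
Why: Standard phenol silylation gives a bulky silyl ether that should withstand n-BuLi, BF3·OEt2 at low temperature, zerovalent palladium and K2CO3, and that sits para to the carbon to be metalated so that no silyl migration can occur.

Step 7
Reactants: 13 (4-bromo-2-methoxyphenoxy)triisopropylsilane; 10 (1S,5S,6R)-6-[4-(allyloxy)-3-methoxyphenyl]-3,7-dioxabicyclo[3.3.0]octan-2-one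
Product: 15 (1S,5S,6R)-6-[4-(allyloxy)-3-methoxyphenyl]-2-[3-methoxy-4-(triisopropylsilyloxy)phenyl]-3,7-dioxabicyclo[3.3.0]octan-2-ol (hemiketal, C2 epimers), via aryllithium 14 (not isolated)
Conditions: 13 (1.2 equiv), n-BuLi (1.15 equiv), THF, −78 °C; then 10, −78 °C; aq NH4Cl at −78 °C
Reagents that add atoms: none
Why: Bromine–lithium exchange is followed by 1,2-addition of the aryllithium to the γ-lactone, whose tetrahedral lithium alkoxide should persist at −78 °C so that a second addition and epimerisation at C8 are avoided, and the slight deficit of n-BuLi protects the allyl ether.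

Step 8
Reactants: 15 hemiketal
Product: 16 (1S,2S,5S,6R)-6-[4-(allyloxy)-3-methoxyphenyl]-2-[3-methoxy-4-(triisopropylsilyloxy)phenyl]-3,7-dioxabicyclo[3.3.0]octane (Ar1 endo, Ar2 exo)
Conditions: Et3SiH (4 equiv), BF3·OEt2 (1.5 equiv), CH2Cl2, −78 → −40 °C; aq NaHCO3
Reagents that add atoms: none
Why: In this ionic silane reduction of a hemiketal BF3·OEt2 should ionise the tertiary, aryl- and oxygen-stabilised C7 far faster than the secondary benzylic ether at C7', and Et3SiH delivers hydride to the convex face of the cis-fused oxocarbenium ion, which places H7 exo and Ar1 endo (7S).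

Step 9
Reactants: 16 allyl ether
Product: 17 4-{(1S,2R,5S,6S)-6-[3-methoxy-4-(triisopropylsilyloxy)phenyl]-3,7-dioxabicyclo[3.3.0]octan-2-yl}-2-methoxyphenol (core as in 16, Ar2 phenol free)
Conditions: Pd(PPh3)4 (5 mol %), morpholine (5 equiv), THF, rt
Reagents that add atoms: none
Why: In this Tsuji–Trost-type deallylation zerovalent palladium ionises the aryl allyl ether to a π-allyl complex that morpholine captures, under neutral conditions that should touch neither the TIPS ether nor the benzylic ethers.

Step 10
Reactants: 17 phenol; 18 prenyl bromide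
Product: 19 (1S,2S,5S,6R)-2-[3-methoxy-4-(triisopropylsilyloxy)phenyl]-6-[3-methoxy-4-(3-methylbut-2-enyloxy)phenyl]-3,7-dioxabicyclo[3.3.0]octane
Conditions: prenyl bromide (1.2 equiv), K2CO3, acetone, rt
Reagents that add atoms: prenyl bromide (18), CC(C)=CCBr
Why: Williamson etherification of the only free phenol installs the acid-sensitive prenyl group after the last Lewis-acid step, and the TIPS ether should resist K2CO3 in acetone.

Step 11
Reactants: 19 TIPS ether
Product: 20 target, (1S,2S,5S,6R)-2-(4-hydroxy-3-methoxyphenyl)-6-[3-methoxy-4-(3-methylbut-2-enyloxy)phenyl]-3,7-dioxabicyclo[3.3.0]octane (7S,8S,8'S,7'R)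
Conditions: Bu4NF (1.1 equiv), AcOH (1.1 equiv), THF, 0 °C
Reagents that add atoms: none
Why: Fluoride desilylation spares the prenyl ether, and the acetic acid buffer avoids a free phenoxide that could open ring A through a quinone methide and epimerise the endo C7 centre.

**Compound list**

1 | coniferaldehyde, (E)-3-(4-hydroxy-3-methoxyphenyl)prop-2-enal | COc1cc(/C=C/C=O)ccc1O | starting material
2 | allyl bromide | C=CCBr | starting material
3 | (E)-3-[4-(allyloxy)-3-methoxyphenyl]prop-2-enal | COc1cc(/C=C/C=O)ccc1OCC=C | intermediate
4 | dimethyl bromomalonate | COC(=O)C(Br)C(=O)OC | starting material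
5 | dimethyl (2S,3R)-2-formyl-3-[4-(allyloxy)-3-methoxyphenyl]cyclopropane-1,1-dicarboxylate | O=C[C@H]1[C@H](c2ccc(OCC=C)c(OC)c2)C1(C(=O)OC)C(=O)OC | intermediate
6 | dimethyl (2S,3R)-2-(hydroxymethyl)-3-[4-(allyloxy)-3-methoxyphenyl]cyclopropane-1,1-dicarboxylate | OC[C@H]1[C@H](c2ccc(OCC=C)c(OC)c2)C1(C(=O)OC)C(=O)OC | intermediate
7 | methyl (1R,5S,6R)-6-[4-(allyloxy)-3-methoxyphenyl]-2-oxo-3-oxabicyclo[3.1.0]hexane-1-carboxylate | O=C1OC[C@H]2[C@H](c3ccc(OCC=C)c(OC)c3)[C@@]12C(=O)OC | intermediate
8 | formaldehyde | C=O | starting material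
9 | methyl (1S,5S,6R)-6-[4-(allyloxy)-3-methoxyphenyl]-2-oxo-3,7-dioxabicyclo[3.3.0]octane-1-carboxylate | O=C1OC[C@@H]2[C@@]1(C(=O)OC)CO[C@H]2c1ccc(OCC=C)c(OC)c1 | intermediate
10 | (1S,5S,6R)-6-[4-(allyloxy)-3-methoxyphenyl]-3,7-dioxabicyclo[3.3.0]octan-2-one | O=C1OC[C@@H]2[C@H]1CO[C@H]2c1ccc(OCC=C)c(OC)c1 | intermediate
11 | 4-bromo-2-methoxyphenol | COc1cc(Br)ccc1O | starting material
12 | chlorotriisopropylsilane | CC(C)[Si](Cl)(C(C)C)C(C)C | starting material
13 | (4-bromo-2-methoxyphenoxy)triisopropylsilane | COc1cc(Br)ccc1O[Si](C(C)C)(C(C)C)C(C)C | intermediate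
14 | [3-methoxy-4-(triisopropylsilyloxy)phenyl]lithium | COc1cc([Li])ccc1O[Si](C(C)C)(C(C)C)C(C)C | intermediate
15 | (1S,5S,6R)-6-[4-(allyloxy)-3-methoxyphenyl]-2-[3-methoxy-4-(triisopropylsilyloxy)phenyl]-3,7-dioxabicyclo[3.3.0]octan-2-ol (C2 epimers) | OC1(c2ccc(O[Si](C(C)C)(C(C)C)C(C)C)c(OC)c2)OC[C@@H]2[C@H]1CO[C@H]2c1ccc(OCC=C)c(OC)c1 | intermediate
16 | (1S,2S,5S,6R)-6-[4-(allyloxy)-3-methoxyphenyl]-2-[3-methoxy-4-(triisopropylsilyloxy)phenyl]-3,7-dioxabicyclo[3.3.0]octane | COc1cc([C@H]2OC[C@@H]3[C@H]2CO[C@H]3c2ccc(OCC=C)c(OC)c2)ccc1O[Si](C(C)C)(C(C)C)C(C)C | intermediate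
17 | 4-{(1S,2R,5S,6S)-6-[3-methoxy-4-(triisopropylsilyloxy)phenyl]-3,7-dioxabicyclo[3.3.0]octan-2-yl}-2-methoxyphenol | COc1cc([C@H]2OC[C@@H]3[C@H]2CO[C@H]3c2ccc(O)c(OC)c2)ccc1O[Si](C(C)C)(C(C)C)C(C)C | intermediate
18 | prenyl bromide, 1-bromo-3-methylbut-2-ene | CC(C)=CCBr | starting material
19 | (1S,2S,5S,6R)-2-[3-methoxy-4-(triisopropylsilyloxy)phenyl]-6-[3-methoxy-4-(3-methylbut-2-enyloxy)phenyl]-3,7-dioxabicyclo[3.3.0]octane | COc1cc([C@H]2OC[C@@H]3[C@H]2CO[C@H]3c2ccc(OCC=C(C)C)c(OC)c2)ccc1O[Si](C(C)C)(C(C)C)C(C)C | intermediate
20 | (1S,2S,5S,6R)-2-(4-hydroxy-3-methoxyphenyl)-6-[3-methoxy-4-(3-methylbut-2-enyloxy)phenyl]-3,7-dioxabicyclo[3.3.0]octane | COc1cc([C@H]2OC[C@@H]3[C@H]2CO[C@H]3c2ccc(OCC=C(C)C)c(OC)c2)ccc1O | target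

**Step count**

Total step count: 11. Longest linear sequence: 10 (steps 1–5 and 7–11). Step 6 is a one-step branch.

**Steps most likely to fail**

**1. Step 4 (the labelled step).**
- What may go wrong:
  - The opened ion pair may be lost before formaldehyde is taken up, through proton loss from C8', alkylation of a second arene or ester participation.
  - Formaldehyde may polymerise or be taken up twice.
  - The closure may show poor exo/endo control at C7'.
- Fallback (known reactions only): the same two bonds are made one at a time on the monocyclic diester, where C8 is not yet stereogenic. It sets out from 5 and comes back at 9.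
- Aldehyde 5 is reduced (NaBH4, MeOH–THF, −20 °C). The crude alcohol is silylated at once (TBDPSCl, imidazole, CH2Cl2) to the cyclopropane silyl ether F1.
- Lewis-acid-catalysed nucleophilic ring opening of this donor–acceptor cyclopropane with methanol (Sc(OTf)3 cat., MeOH–CH2Cl2, 0 °C) gives the benzylic methyl ether malonate F2 as C7' epimers.
- Base-mediated hydroxymethylation of the monosubstituted malonate (aqueous CH2O, K2CO3, THF) forms C8–C9 in the hydroxymethyl malonate F3.
- Catalytic camphorsulfonic acid in CH2Cl2 ionises the benzylic ether, and the C9 hydroxyl closes ring B to the 4,5-trans tetrahydrofuran diester F4. The trans relation should be favoured under reversible ionisation.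
- Bu4NF/AcOH then frees the C9' hydroxyl, which lactonises on the ester cis to it and gives 9.

**2. Step 8.**
- What may go wrong:
  - Ionisation at C7'–O, or re-ionisation at the newly formed C7–O, may compete with hemiketal ionisation. This would lead to epimerisation of the endo aryl group to exo or to reductive opening of a ring.
  - Facial selectivity of hydride delivery may be incomplete.
- Fallback: C7 is set by reagent control and ring A is closed without breaking the C7–O bond. It sets out from 15 and comes back at 16.
- The open hydroxy-ketone tautomer of 15 is reduced by Corey–Bakshi–Shibata reduction (Me-oxazaborolidine of the enantiomeric series that gives the drawn C7 epimer, BH3·SMe2, THF, −20 °C) to the (7S)-configured diol F5.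
- Mitsunobu cyclodehydration (PPh3, DIAD, THF, 0 °C) activates the primary C9' hydroxyl. The C7 hydroxyl displaces it (5-exo-tet) with retention at C7, giving 16 under non-acidic conditions.

**3. Step 5.**
- What may go wrong:
  - Dealkylation at the hindered quaternary ester may be slow and force longer heating.
  - Longer heating could bring the onset of aromatic Claisen rearrangement of the allyl ether, β-elimination across C8–C9 or chloride attack at C9'.
- Fallback: hydrolytic removal at lower temperature. It sets out from 9 and comes back at 10.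
- LiOH (THF–H2O, 0 °C → rt) saponifies the ester, with transient lactone opening. Acidification to pH 2 relactonises the material to the lactone carboxylic acid F6.
- The malonic-type acid is decarboxylated in toluene at 100 °C with catalytic Et3N. Protonation at C8 again gives only the cis-fused 10.

**Further compounds**

F1 | step 4 | dimethyl (2S,3R)-2-[(tert-butyldiphenylsilyloxy)methyl]-3-[4-(allyloxy)-3-methoxyphenyl]cyclopropane-1,1-dicarboxylate | CC(C)(C)[Si](c1ccccc1)(c1ccccc1)OC[C@H]1[C@H](c2ccc(OCC=C)c(OC)c2)C1(C(=O)OC)C(=O)OC
F2 | step 4 | dimethyl 2-{(2S)-1-[4-(allyloxy)-3-methoxyphenyl]-1-methoxy-3-(tert-butyldiphenylsilyloxy)propan-2-yl}malonate (C7' epimers) | CC(C)(C)[Si](c1ccccc1)(c1ccccc1)OC[C@@H](C(OC)c1ccc(OCC=C)c(OC)c1)C(C(=O)OC)C(=O)OC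
F3 | step 4 | dimethyl 2-(hydroxymethyl)-2-{(2S)-1-[4-(allyloxy)-3-methoxyphenyl]-1-methoxy-3-(tert-butyldiphenylsilyloxy)propan-2-yl}malonate (C7' epimers) | CC(C)(C)[Si](c1ccccc1)(c1ccccc1)OC[C@@H](C(OC)c1ccc(OCC=C)c(OC)c1)C(CO)(C(=O)OC)C(=O)OC
F4 | step 4 | dimethyl (4S,5R)-5-[4-(allyloxy)-3-methoxyphenyl]-4-[(tert-butyldiphenylsilyloxy)methyl]dihydrofuran-3,3(2H)-dicarboxylate | COC(=O)C1(C(=O)OC)CO[C@@H](c2ccc(OCC=C)c(OC)c2)[C@@H]1CO[Si](c1ccccc1)(c1ccccc1)C(C)(C)C
F5 | step 8 | (S)-{(3S,4S,5R)-5-[4-(allyloxy)-3-methoxyphenyl]-4-(hydroxymethyl)tetrahydrofuran-3-yl}[3-methoxy-4-(triisopropylsilyloxy)phenyl]methanol | O[C@H](c1ccc(O[Si](C(C)C)(C(C)C)C(C)C)c(OC)c1)[C@@H]1CO[C@@H](c2ccc(OCC=C)c(OC)c2)[C@@H]1CO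
F6 | step 5 | (1S,5S,6R)-6-[4-(allyloxy)-3-methoxyphenyl]-2-oxo-3,7-dioxabicyclo[3.3.0]octane-1-carboxylic acid | O=C1OC[C@@H]2[C@@]1(C(=O)O)CO[C@H]2c1ccc(OCC=C)c(OC)c1
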